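## The problem

Hansforester J is an open-chain tetramer, read here as A–B–C–D, held together by three ester bonds. Unit A is (R)-1-(3,5-dihydroxyphenyl)propan-2-ol, unit B an inner (R)-3-oxybutanoyl group, unit C a 2,4-dihydroxy-6-[(R)-2-oxypropyl]benzoyl group (ring C numbered from the carboxyl-bearing C1) and unit D a terminal (R)-3-hydroxybutanoyl group. No ring has to be closed apart from the two benzene rings, which can be bought or elaborated.

All four stereocentres are secondary carbinol carbons of (R) configuration. Each is separated from the next by an ester linkage and several atoms, so none can direct another, and each must be bought or set by a reagent.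

The hardest connection is the ester between the C1 carboxyl of ring C, flanked by the C2 oxygen and the C6 side chain, and the secondary carbinol of unit B. Acyl activation of such a 2,6-disubstituted benzoic acid is slow, whereas alkylation of its carboxylate is not.

The finished molecule carries two 3-acyloxybutanoate esters and one 3-hydroxybutanoate ester, which eliminate to crotonates or undergo acyl transfer with base, and four free resorcinol hydroxyls. The closing steps therefore have to be neutral, and the protecting groups must fall under hydrogenolysis. A free 2-hydroxypropyl group at C6 also closes readily onto the C1 carboxyl as a six-membered lactone, which would mask the two functions that must be esterified differently.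

Ring C has two adjacent carbon substituents (carboxyl at C1, CH2 at C6) next to an oxygen at C2. This is the pattern left when a 3-alkoxybenzyne takes a carbon nucleophile at the carbon remote from oxygen and an electrophile at the carbon beside it. The aryne needed comes from a symmetric 3,5-dioxygenated phenol.

## Retrosynthesis

**Unmasking.** Target 26 is traced to its pentabenzyl ether 25 by cutting five O–benzyl bonds. Benzyl is chosen for all four phenols and for the unit D hydroxyl because one neutral hydrogenolysis then ends the synthesis, and none of the ester C–O bonds of 25 is benzylic. The forward step must leave three aliphatic ester bonds and four stereocentres untouched.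

**Central ester.** Compound 25 is cut at the bond between the carboxylate oxygen of ring C and the carbinol carbon of unit B, giving acid 17 and alcohol 24. The A–B and C–D esters are ordinary acylations and could be cut instead, but the central cut divides the molecule into halves of similar size and allows the hindered benzoate to be formed by alkylation of its carboxylate. The forward reaction is a Mitsunobu esterification, which inverts the carbinol, so 24 carries the (S)-3-hydroxybutanoate and the (R) centre of unit B arises in the coupling.

**A–B half.** Alcohol 24 is traced to acetoacetate 23 by removing the carbinol hydrogen pair, and 23 to alcohol 21 and dioxinone 22 by cutting the A–B ester bond. Catalyst-controlled hydrogenation of the β-keto ester sets the (S) centre and needs no protecting group on the hydroxybutanoate. Alcohol 21 is cut at the aryl–CH2 bond to bromide 18 and (R)-propylene oxide 19 (through arylmagnesium 20), so the unit A stereocentre is bought.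

**C–D half.** Acid 17 is traced to its tert-butyl ester 16, and 16 is cut at the C–D ester bond to alcohol 12 and acid 15. Acid 15 comes from methyl (R)-3-hydroxybutanoate 13 through benzyl ether 14. A tert-butyl ester is preferred to a methyl ester on ring C for two reasons. It resists attack by the neighbouring hydroxyl, so the lactone never forms. It also leaves by alkyl–oxygen cleavage in acid, so the crowded carbonyl need not be attacked and the unit D ester is not endangered by hydroxide.

**Side-chain stereocentre.** Alcohol 12 is traced to ketone 11, ketone 11 to allyl compound 10 and 10 to acid 9. The allyl group is thus a masked (R)-2-hydroxypropyl group: a Wacker oxidation places the oxygen and an (R)-selective ketoreductase sets the configuration. Methyl ketones of the 1-arylpropan-2-one class are standard substrates for such enzymes.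

**Key disconnection.** Acid 9 is cut at two bonds of ring C at once, C6–CH2 and C1–carboxyl, giving sulfonate 3, allylmagnesium chloride 4 and carbon dioxide 5. In the forward direction 3 gives arylmagnesium 6, which collapses to aryne 7; 4 adds to give arylmagnesium 8, and 5 quenches it. Stepwise substitution of a resorcinol would need separate formylation or halogenation and cross-coupling steps and would raise a regiochemical question at each. The aryne route installs both carbon arms in one flask, with the regiochemistry governed by the benzyloxy group beside the triple bond.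

**Aryne precursor.** Sulfonate 3 is traced to iodophenol 2 by cutting the S–O bond, and 2 to the symmetric phenol 1 by cutting the C–I bond. The forward iodination must go ortho to the hydroxyl (C2 and C6 are equivalent) and not to C4 between the two benzyloxy groups.

## Roads not taken

**Alternative 1:** Ring C is built from open-chain pieces by cutting the ring C1–C6 and C2–C3 bonds. In the forward direction the sodium enolate of dimethyl malonate A3 adds to the β-carbon of the silyloxy enone A2, the methyl ketone enolate closes onto one malonate ester, and the cyclic dione is dehydrogenated in the same flask to the resorcylate ester A1.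
- Merits: the side-chain stereocentre is bought with A2, so no asymmetric step is needed for ring C, and the substitution pattern follows from connectivity, with no regiochemical question. In this respect it is better than the chosen plan, which needs an enzyme.
- Weak points: A1 is a methyl ester of a 2,6-disubstituted benzoate with two free phenols. The phenols must be protected and the ester cleaved under forcing conditions, or the lactone must be accepted after desilylation. The aromatisation uses a halogenating oxidant on a ring that becomes an electron-rich resorcinol. A2 can lose its silyloxy group by vinylogous elimination under the alkoxide conditions.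
- Comparison: the chosen plan sets against this a free acid with benzyl ethers already in place, obtained directly from the key step, and no hydrolysis of a hindered ester.

**Alternative 2:** The C6–CH2 bond and the lactone C–O bond are cut. In the forward direction potassium 2,4-bis(benzyloxy)benzoate A5 is palladated at C6 by a divalent palladium carboxylate catalyst with a mono-protected amino acid ligand, the aryl–palladium bond opens (R)-propylene oxide 19 at its CH2 carbon, and the alkoxide closes to lactone A4.
- Merits: this is the shortest entry to ring C. The carbon arm and its stereocentre arrive in one step, and only one ortho C–H bond is available, so the site is unambiguous.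
- Weak points: the product is the lactone, so the carboxyl is tied up by the very oxygen that must carry unit D. It has to be opened, the carboxylate trapped, the alcohol acylated and the carboxyl released again, through a hydroxy ester that tends to re-close. The tolerance of the C–H activation for an electron-rich ring with an ortho alkoxy group and two benzyl ethers is also an open question.
- Comparison: counted to acid 17, this road needs about five steps against eight in the chosen plan, so it is better in step economy. The chosen plan sets against it a route that never passes through the lactone and predictable magnesium chemistry in the ring-substituting step.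

**Alternative 3:** The ring C1–C2 and C5–C6 bonds are cut. In the forward direction the ynoate A7, which already carries units A, B and D, undergoes [4+2] cycloaddition with the bis(silyloxy) diene A8, and elimination of the methoxy and silyl groups aromatises the adduct to the tribenzyl ether A6.
- Merits: this is the most convergent road. Ring C appears last with its phenols free, and the hindered benzoate ester never has to be made, because the ester is formed on an unhindered alkynoic acid. In these respects it is better than the chosen plan.
- Weak points: a β-alkyl ynoate is a modest dienophile and needs heat. A7 has a homopropargylic acyloxy group and two β-acyloxy ester units that can eliminate under those conditions. The diene is sensitive. A failure would consume the fully assembled A–B–D material in the last carbon–carbon bond-forming step.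
- Comparison: the chosen plan forms the ring C bonds at the start on inexpensive material and keeps the late stage to esterifications and a hydrogenolysis.

Key step: step 3

Assumption: all four stereocentres are read from the structure as (R), and the (R)-selective ketoreductase of step 6 is taken to be the NADPH-dependent alcohol dehydrogenase of Lactobacillus brevis or an engineered anti-Prelog variant found by screening.

## Route

Step 1
Reactants: 1 3,5-bis(benzyloxy)phenol
Product: 2 3,5-bis(benzyloxy)-2-iodophenol
Conditions: NIS (1.0 equiv), CH2Cl2, −78 → −20 °C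
Reagents that add atoms: N-iodosuccinimide, O=C1CCC(=O)N1I
Why: Electrophilic aromatic iodination of a phloroglucinol-type ring; C2 and C6 are equivalent and less crowded than C4 between the two benzyloxy groups, so the bulky iodine electrophile should enter ortho to the hydroxyl, and one equivalent at low temperature limits di-iodination.

Step 2
Reactants: 2 3,5-bis(benzyloxy)-2-iodophenol
Product: 3 3,5-bis(benzyloxy)-2-iodophenyl 4-chlorobenzenesulfonate
Conditions: 4-ClC6H4SO2Cl, Et3N, DMAP (cat.), CH2Cl2, 0 °C → rt
Reagents that add atoms: 4-chlorobenzenesulfonyl chloride, O=S(=O)(Cl)c1ccc(Cl)cc1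
Why: O-Sulfonylation of a phenol with an arenesulfonyl chloride and amine base; the arenesulfonate is the leaving group for the later elimination and is stable to chromatography.

Step 3
Reactants: 3 3,5-bis(benzyloxy)-2-iodophenyl 4-chlorobenzenesulfonate; 4 allylmagnesium chloride; 5 carbon dioxide
Product: 9 2-allyl-4,6-bis(benzyloxy)benzoic acid, via magnesiated aryl sulfonate 6 (not isolated), via 3,5-bis(benzyloxy)benzyne 7 (not isolated), via 2-allylarylmagnesium chloride 8 (not isolated)
Conditions: iPrMgCl (1.05 equiv), THF, −78 °C; 4 (2.5 equiv), −78 → 0 °C; CO2 (5, gas), −20 °C → rt; 1 M HCl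
Reagents that add atoms: none
Why: Iodine–magnesium exchange with iPrMgCl at −78 °C gives arylmagnesium 6, which on warming loses magnesium 4-chlorobenzenesulfonate to give aryne 7, its triple bond spanning the former C–I and C–O carbons. Allylmagnesium chloride 4, present in excess, adds across the strained triple bond (aryne carbomagnesiation) to give 8, and CO2 then carboxylates the new aryl–magnesium bond to give 9 after acidification, so the C6–CH2 and C1–carboxyl bonds of ring C form in one flask. The closest known reaction type is the addition of magnesium nucleophiles to arynes released from 2-magnesiated aryl sulfonates with electrophilic quench of the resulting arylmagnesium, together with the distal addition of carbon nucleophiles to 3-alkoxyarynes. No ring closes and no stereocentre is formed. The selectivity needed is regiochemical: the benzyloxy group beside the triple bond withdraws through the σ framework and distorts the aryne so that the carbon remote from it is the more electrophilic, and the carbanion develops beside oxygen where induction and chelation of magnesium stabilise it, so allyl enters at C6 and magnesium at C1. The second benzyloxy group lies further from the triple bond, has only a minor and opposing inductive influence, and is not expected to overturn this bias. Chemoselectivity is secured by using one equivalent of iPrMgCl, consumed in the exchange before the aryne is released, so that 4 is the only nucleophile present in quantity when 7 forms.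

Step 4
Reactants: 9 2-allyl-4,6-bis(benzyloxy)benzoic acid
Product: 10 tert-butyl 2-allyl-4,6-bis(benzyloxy)benzoate
Conditions: Cl3CC(=NH)OtBu (3 equiv), CH2Cl2/cyclohexane, rt
Reagents that add atoms: tert-butyl 2,2,2-trichloroacetimidate, CC(C)(C)OC(=N)C(Cl)(Cl)Cl
Why: Alkylative esterification: the acid protonates the imidate and the carboxylate captures the tert-butyl group, so the crowded carbonyl carbon is never attacked; the tert-butyl ester is chosen because it resists later lactonisation.

Step 5
Reactants: 10 tert-butyl 2-allyl-4,6-bis(benzyloxy)benzoate
Product: 11 tert-butyl 2,4-bis(benzyloxy)-6-(2-oxopropyl)benzoate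
Conditions: PdCl2 (10 mol %), CuCl (1 equiv), O2 (1 atm), DMF/H2O 7:1, rt
Reagents that add atoms: water, O
Why: Tsuji–Wacker oxidation: divalent palladium activates the terminal alkene for Markovnikov attack by water and β-hydride elimination gives the methyl ketone, while CuCl and O2 reoxidise zerovalent palladium; ester and benzyl ethers are inert.

Step 6
Reactants: 11 tert-butyl 2,4-bis(benzyloxy)-6-(2-oxopropyl)benzoate
Product: 12 tert-butyl 2,4-bis(benzyloxy)-6-[(2R)-2-hydroxypropyl]benzoate
Conditions: Lactobacillus brevis alcohol dehydrogenase ((R)-selective), NADP+ (cat.), MgCl2 (1 mM), 2-propanol (15% v/v), DMSO (5% v/v), phosphate buffer pH 7.0, 30 °C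
Reagents that add atoms: none
Why: Ketoreductase reduction of a methyl ketone of the 1-arylpropan-2-one class; the anti-Prelog enzyme delivers hydride from NADPH to the Si face, giving the (R)-carbinol under catalyst control, with 2-propanol regenerating the cofactor. At neutral pH the bulky tert-butyl ester is not attacked by the new hydroxyl, so no lactone should form.

Step 7
Reactants: 13 methyl (R)-3-hydroxybutanoate
Product: 14 methyl (R)-3-(benzyloxy)butanoate
Conditions: BnOC(=NH)CCl3 (1.3 equiv), TfOH (cat.), CH2Cl2/cyclohexane, 0 °C → rt
Reagents that add atoms: benzyl 2,2,2-trichloroacetimidate, N=C(OCc1ccccc1)C(Cl)(Cl)Cl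
Why: Acid-catalysed O-benzylation with the trichloroacetimidate; no alkoxide is formed, so the β-hydroxy ester cannot undergo retro-aldol cleavage or elimination, and the stereocentre is not involved.

Step 8
Reactants: 14 methyl (R)-3-(benzyloxy)butanoate
Product: 15 (R)-3-(benzyloxy)butanoic acid
Conditions: LiOH, THF/H2O, 0 °C → rt; then 1 M HCl
Reagents that add atoms: lithium hydroxide, [Li+].[OH-]
Why: Saponification of an unhindered methyl ester; benzyloxide is a poor leaving group, so elimination to crotonate should not compete at this temperature.

Step 9
Reactants: 12 tert-butyl 2,4-bis(benzyloxy)-6-[(2R)-2-hydroxypropyl]benzoate; 15 (R)-3-(benzyloxy)butanoic acid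
Product: 16 tert-butyl 2,4-bis(benzyloxy)-6-[(2R)-2-{[(3R)-3-(benzyloxy)butanoyl]oxy}propyl]benzoate
Conditions: EDC·HCl, DMAP (cat.), CH2Cl2, 0 °C → rt
Reagents that add atoms: none
Why: Steglich esterification of a secondary alcohol with an unhindered acid; the carbinol C–O bond is not broken, so the (R) centre of unit C is retained, and the tert-butyl ester does not lactonise under DMAP.

Step 10
Reactants: 16 tert-butyl 2,4-bis(benzyloxy)-6-[(2R)-2-{[(3R)-3-(benzyloxy)butanoyl]oxy}propyl]benzoate
Product: 17 2,4-bis(benzyloxy)-6-[(2R)-2-{[(3R)-3-(benzyloxy)butanoyl]oxy}propyl]benzoic acid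
Conditions: TFA/CH2Cl2 1:4, 0 °C → rt
Reagents that add atoms: none
Why: Acidolysis of the tert-butyl ester by alkyl–oxygen cleavage (loss of 2-methylpropene), which is independent of carbonyl crowding; the secondary alkyl ester and the benzyl ethers should survive short exposure, and the acylated side-chain oxygen can no longer lactonise.

Step 11
Reactants: 18 1,3-bis(benzyloxy)-5-bromobenzene; 19 (R)-propylene oxide
Product: 21 (R)-1-[3,5-bis(benzyloxy)phenyl]propan-2-ol, via arylmagnesium bromide 20 (not isolated)
Conditions: Mg, THF, reflux; CuI (10 mol %), 19, −30 → 0 °C; aq. NH4Cl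
Reagents that add atoms: none
Why: Copper-catalysed opening of a terminal epoxide by an aryl Grignard reagent at the unsubstituted carbon; the stereocentre of 19 is not a reacting centre, so its (R) configuration is carried into 21.

Step 12
Reactants: 21 (R)-1-[3,5-bis(benzyloxy)phenyl]propan-2-ol; 22 2,2,6-trimethyl-4H-1,3-dioxin-4-one
Product: 23 (R)-1-[3,5-bis(benzyloxy)phenyl]propan-2-yl 3-oxobutanoate
Conditions: toluene, 110 °C
Reagents that add atoms: none
Why: Thermal retro-[4+2] fragmentation of the dioxinone releases acetylketene, which the secondary alcohol traps (acetoacetylation) under neutral conditions with the carbinol configuration retained.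

Step 13
Reactants: 23 (R)-1-[3,5-bis(benzyloxy)phenyl]propan-2-yl 3-oxobutanoate
Product: 24 (R)-1-[3,5-bis(benzyloxy)phenyl]propan-2-yl (S)-3-hydroxybutanoate
Conditions: H2 (10 atm), RuCl2[(S)-BINAP] (1 mol %), EtOH/CH2Cl2, 50 °C
Reagents that add atoms: none
Why: Noyori asymmetric hydrogenation of a β-keto ester; the chelated keto ester is reduced under catalyst control, the (S)-BINAP complex giving the (S)-3-hydroxy ester irrespective of the remote (R) centre, and this homogeneous catalyst leaves benzyl ethers intact.

Step 14
Reactants: 17 2,4-bis(benzyloxy)-6-[(2R)-2-{[(3R)-3-(benzyloxy)butanoyl]oxy}propyl]benzoic acid; 24 (R)-1-[3,5-bis(benzyloxy)phenyl]propan-2-yl (S)-3-hydroxybutanoate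
Product: 25 (2R)-4-{[(2R)-1-(3,5-bis(benzyloxy)phenyl)propan-2-yl]oxy}-4-oxobutan-2-yl 2,4-bis(benzyloxy)-6-[(2R)-2-{[(3R)-3-(benzyloxy)butanoyl]oxy}propyl]benzoate
Conditions: PPh3, DIAD, toluene, 0 °C → rt
Reagents that add atoms: none
Why: Mitsunobu esterification: the carboxylate of 17 displaces the oxyphosphonium derived from 24 in an SN2 step with inversion, turning the (S) carbinol into the (R) centre of unit B; the bond forms at the carbinol carbon, so the crowded carbonyl of ring C is bypassed.

Step 15
Reactants: 25 (2R)-4-{[(2R)-1-(3,5-bis(benzyloxy)phenyl)propan-2-yl]oxy}-4-oxobutan-2-yl 2,4-bis(benzyloxy)-6-[(2R)-2-{[(3R)-3-(benzyloxy)butanoyl]oxy}propyl]benzoate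
Product: 26 Hansforester J
Conditions: H2 (1 atm), 10% Pd/C, EtOAc, rt
Reagents that add atoms: none
Why: Hydrogenolysis of four aryl benzyl ethers and one alkyl benzyl ether under neutral conditions; no ester C–O bond is benzylic, so the three ester links and the four stereocentres should be untouched.

## Compound list

1 | 3,5-bis(benzyloxy)phenol | Oc1cc(OCc2ccccc2)cc(OCc2ccccc2)c1 | starting material
2 | 3,5-bis(benzyloxy)-2-iodophenol | Oc1cc(OCc2ccccc2)cc(OCc2ccccc2)c1I | intermediate
3 | 3,5-bis(benzyloxy)-2-iodophenyl 4-chlorobenzenesulfonate | Ic1c(OCc2ccccc2)cc(OCc2ccccc2)cc1OS(=O)(=O)c1ccc(Cl)cc1 | intermediate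
4 | allylmagnesium chloride | C=CC[Mg]Cl | starting material
5 | carbon dioxide | O=C=O | starting material
6 | [2,4-bis(benzyloxy)-6-(4-chlorobenzenesulfonyloxy)phenyl]magnesium chloride | Cl[Mg]c1c(OCc2ccccc2)cc(OCc2ccccc2)cc1OS(=O)(=O)c1ccc(Cl)cc1 | intermediate
7 | 3,5-bis(benzyloxy)benzyne (3,5-bis(benzyloxy)-1,2-didehydrobenzene) | C1#CC(OCc2ccccc2)=CC(OCc2ccccc2)=C1 | intermediate
8 | [2-allyl-4,6-bis(benzyloxy)phenyl]magnesium chloride | C=CCc1cc(OCc2ccccc2)cc(OCc2ccccc2)c1[Mg]Cl | intermediate
9 | 2-allyl-4,6-bis(benzyloxy)benzoic acid | C=CCc1cc(OCc2ccccc2)cc(OCc2ccccc2)c1C(=O)O | intermediate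
10 | tert-butyl 2-allyl-4,6-bis(benzyloxy)benzoate | C=CCc1cc(OCc2ccccc2)cc(OCc2ccccc2)c1C(=O)OC(C)(C)C | intermediate
11 | tert-butyl 2,4-bis(benzyloxy)-6-(2-oxopropyl)benzoate | CC(=O)Cc1cc(OCc2ccccc2)cc(OCc2ccccc2)c1C(=O)OC(C)(C)C | intermediate
12 | tert-butyl 2,4-bis(benzyloxy)-6-[(2R)-2-hydroxypropyl]benzoate | C[C@@H](O)Cc1cc(OCc2ccccc2)cc(OCc2ccccc2)c1C(=O)OC(C)(C)C | intermediate
13 | methyl (R)-3-hydroxybutanoate | COC(=O)C[C@@H](C)O | starting material
14 | methyl (R)-3-(benzyloxy)butanoate | COC(=O)C[C@@H](C)OCc1ccccc1 | intermediate
15 | (R)-3-(benzyloxy)butanoic acid | OC(=O)C[C@@H](C)OCc1ccccc1 | intermediate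
16 | tert-butyl 2,4-bis(benzyloxy)-6-[(2R)-2-{[(3R)-3-(benzyloxy)butanoyl]oxy}propyl]benzoate | CC(C)(C)OC(=O)c1c(OCc2ccccc2)cc(OCc2ccccc2)cc1C[C@@H](C)OC(=O)C[C@@H](C)OCc1ccccc1 | intermediate
17 | 2,4-bis(benzyloxy)-6-[(2R)-2-{[(3R)-3-(benzyloxy)butanoyl]oxy}propyl]benzoic acid | OC(=O)c1c(OCc2ccccc2)cc(OCc2ccccc2)cc1C[C@@H](C)OC(=O)C[C@@H](C)OCc1ccccc1 | intermediate
18 | 1,3-bis(benzyloxy)-5-bromobenzene | Brc1cc(OCc2ccccc2)cc(OCc2ccccc2)c1 | starting material
19 | (R)-propylene oxide | C[C@@H]1CO1 | starting material
20 | [3,5-bis(benzyloxy)phenyl]magnesium bromide | Br[Mg]c1cc(OCc2ccccc2)cc(OCc2ccccc2)c1 | intermediate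
21 | (R)-1-[3,5-bis(benzyloxy)phenyl]propan-2-ol | C[C@@H](O)Cc1cc(OCc2ccccc2)cc(OCc2ccccc2)c1 | intermediate
22 | 2,2,6-trimethyl-4H-1,3-dioxin-4-one | CC1=CC(=O)OC(C)(C)O1 | starting material
23 | (R)-1-[3,5-bis(benzyloxy)phenyl]propan-2-yl 3-oxobutanoate | C[C@H](Cc1cc(OCc2ccccc2)cc(OCc2ccccc2)c1)OC(=O)CC(C)=O | intermediate
24 | (R)-1-[3,5-bis(benzyloxy)phenyl]propan-2-yl (S)-3-hydroxybutanoate | C[C@H](Cc1cc(OCc2ccccc2)cc(OCc2ccccc2)c1)OC(=O)C[C@H](C)O | intermediate
25 | penta-O-benzyl Hansforester J: (2R)-4-{[(2R)-1-(3,5-bis(benzyloxy)phenyl)propan-2-yl]oxy}-4-oxobutan-2-yl 2,4-bis(benzyloxy)-6-[(2R)-2-{[(3R)-3-(benzyloxy)butanoyl]oxy}propyl]benzoate | C[C@H](Cc1cc(OCc2ccccc2)cc(OCc2ccccc2)c1)OC(=O)C[C@@H](C)OC(=O)c1c(OCc2ccccc2)cc(OCc2ccccc2)cc1C[C@@H](C)OC(=O)C[C@@H](C)OCc1ccccc1 | intermediate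
26 | Hansforester J | C[C@H](Cc1cc(O)cc(O)c1)OC(=O)C[C@@H](C)OC(=O)c1c(O)cc(O)cc1C[C@@H](C)OC(=O)C[C@@H](C)O | target

## Step count and risks

Total step count: 15. Longest linear sequence: 10 (steps 1–6, 9, 10, 14, 15). Units D (steps 7, 8) and A–B (steps 11–13) are prepared in parallel.

**Step 3 (key step).**
- What may go wrong: the iodine–magnesium exchange may be slow on the electron-rich ring, or the Grignard reagents may attack the sulfonate at sulfur. The aryne may be captured by residual isopropylmagnesium chloride or by aryne-derived arylmagnesium species, giving oligomers. Regiocontrol may be partly lost if the second benzyloxy group counts for more than expected.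
- Fallback: it sets out from bromide 18 and returns at acid 9 without an aryne. Arylmagnesium 20, made from 18 as in step 11, is allylated with allyl bromide and catalytic CuI to give 1-allyl-3,5-bis(benzyloxy)benzene F1. Vilsmeier–Haack formylation (POCl3, DMF) should go to the position ortho to the allyl group and para to a benzyloxy group, in preference to the crowded position between the two ethers, giving 2-allyl-4,6-bis(benzyloxy)benzaldehyde F2. Pinnick oxidation (NaClO2, NaH2PO4, 2-methylbut-2-ene) then gives 9.

**Step 1.**
- What may go wrong: poor regioselectivity, with iodination para to the hydroxyl at C4, and over-iodination of the triply activated ring.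
- Fallback: it sets out from phenol 1 and returns at iodophenol 2 by directed metalation. Phenol 1 is converted with diethylcarbamoyl chloride and K2CO3 into 3,5-bis(benzyloxy)phenyl N,N-diethylcarbamate F3. Lithiation with s-BuLi/TMEDA at −78 °C occurs between the carbamate and a benzyloxy group, the doubly activated site, and iodine quench gives 3,5-bis(benzyloxy)-2-iodophenyl N,N-diethylcarbamate F4. Hydrolysis with NaOH in aqueous ethanol releases 2.

**Step 6.**
- What may go wrong: low conversion, because the large, lipophilic keto ester dissolves poorly in the aqueous medium or fits poorly in the active site, or incomplete enantioselectivity.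
- Fallback: it sets out from ketone 11 and returns at alcohol 12 by resolution. Reduction with NaBH4 gives racemic tert-butyl 2,4-bis(benzyloxy)-6-(2-hydroxypropyl)benzoate F5. Candida antarctica lipase B with vinyl acetate, following the usual enantiopreference of this lipase for methyl carbinols, should acetylate the (R) enantiomer to tert-butyl 2-[(2R)-2-acetoxypropyl]-4,6-bis(benzyloxy)benzoate F6. It leaves tert-butyl 2,4-bis(benzyloxy)-6-[(2S)-2-hydroxypropyl]benzoate F7, which is recycled to 11 by Dess–Martin oxidation. Methanolysis of F6 (K2CO3, MeOH) gives 12.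

**Step 14.**
- What may go wrong: E1cB elimination of the activated β-hydroxy ester to the crotonate instead of substitution, and slow SN2 attack by the hindered carboxylate.
- Fallback: it sets out from acid 17 and keto ester 23 and returns at 25 by acyl transfer with retention. Hydrogenation of 23 with RuCl2[(R)-BINAP] gives (R)-1-[3,5-bis(benzyloxy)phenyl]propan-2-yl (R)-3-hydroxybutanoate F8. Acid 17 is converted under neutral conditions with 1-chloro-N,N,2-trimethylprop-1-en-1-amine into 2,4-bis(benzyloxy)-6-[(2R)-2-{[(3R)-3-(benzyloxy)butanoyl]oxy}propyl]benzoyl chloride F9. F9 acylates F8 (Et3N, DMAP, CH2Cl2) to give 25.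

## Further compounds

F1 | step 3 | 1-allyl-3,5-bis(benzyloxy)benzene | C=CCc1cc(OCc2ccccc2)cc(OCc2ccccc2)c1
F2 | step 3 | 2-allyl-4,6-bis(benzyloxy)benzaldehyde | C=CCc1cc(OCc2ccccc2)cc(OCc2ccccc2)c1C=O
F3 | step 1 | 3,5-bis(benzyloxy)phenyl N,N-diethylcarbamate | CCN(CC)C(=O)Oc1cc(OCc2ccccc2)cc(OCc2ccccc2)c1
F4 | step 1 | 3,5-bis(benzyloxy)-2-iodophenyl N,N-diethylcarbamate | CCN(CC)C(=O)Oc1cc(OCc2ccccc2)cc(OCc2ccccc2)c1I
F5 | step 6 | racemic tert-butyl 2,4-bis(benzyloxy)-6-(2-hydroxypropyl)benzoate | CC(O)Cc1cc(OCc2ccccc2)cc(OCc2ccccc2)c1C(=O)OC(C)(C)C
F6 | step 6 | tert-butyl 2-[(2R)-2-acetoxypropyl]-4,6-bis(benzyloxy)benzoate | C[C@H](Cc1cc(OCc2ccccc2)cc(OCc2ccccc2)c1C(=O)OC(C)(C)C)OC(C)=O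
F7 | step 6 | tert-butyl 2,4-bis(benzyloxy)-6-[(2S)-2-hydroxypropyl]benzoate | C[C@H](O)Cc1cc(OCc2ccccc2)cc(OCc2ccccc2)c1C(=O)OC(C)(C)C
F8 | step 14 | (R)-1-[3,5-bis(benzyloxy)phenyl]propan-2-yl (R)-3-hydroxybutanoate | C[C@H](Cc1cc(OCc2ccccc2)cc(OCc2ccccc2)c1)OC(=O)C[C@@H](C)O
F9 | step 14 | 2,4-bis(benzyloxy)-6-[(2R)-2-{[(3R)-3-(benzyloxy)butanoyl]oxy}propyl]benzoyl chloride | ClC(=O)c1c(OCc2ccccc2)cc(OCc2ccccc2)cc1C[C@@H](C)OC(=O)C[C@@H](C)OCc1ccccc1
A1 | alternative 1 | methyl (R)-2,4-dihydroxy-6-[2-(triisopropylsilyloxy)propyl]benzoate | COC(=O)c1c(O)cc(O)cc1C[C@@H](C)O[Si](C(C)C)(C(C)C)C(C)C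
A2 | alternative 1 | (R,E)-6-(triisopropylsilyloxy)hept-3-en-2-one | CC(=O)/C=C/C[C@@H](C)O[Si](C(C)C)(C(C)C)C(C)C
A3 | alternative 1 | dimethyl malonate | COC(=O)CC(=O)OC
A4 | alternative 2 | (R)-6,8-bis(benzyloxy)-3-methylisochroman-1-one | C[C@@H]1Cc2cc(OCc3ccccc3)cc(OCc3ccccc3)c2C(=O)O1
A5 | alternative 2 | potassium 2,4-bis(benzyloxy)benzoate | [K+].[O-]C(=O)c1ccc(OCc2ccccc2)cc1OCc1ccccc1
A6 | alternative 3 | Hansforester J with ring C phenols free and benzyl ethers on ring A (two) and on the unit D hydroxyl | C[C@H](Cc1cc(OCc2ccccc2)cc(OCc2ccccc2)c1)OC(=O)C[C@@H](C)OC(=O)c1c(O)cc(O)cc1C[C@@H](C)OC(=O)C[C@@H](C)OCc1ccccc1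
A7 | alternative 3 | (2R)-4-{[(2R)-1-(3,5-bis(benzyloxy)phenyl)propan-2-yl]oxy}-4-oxobutan-2-yl (5R)-5-{[(3R)-3-(benzyloxy)butanoyl]oxy}hex-2-ynoate | C[C@H](Cc1cc(OCc2ccccc2)cc(OCc2ccccc2)c1)OC(=O)C[C@@H](C)OC(=O)C#CC[C@@H](C)OC(=O)C[C@@H](C)OCc1ccccc1
A8 | alternative 3 | 1-methoxy-1,3-bis(trimethylsilyloxy)buta-1,3-diene | COC(O[Si](C)(C)C)=CC(=C)O[Si](C)(C)C
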